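Take the amounts first: both flasks get 0.0050 M of free monomer and 100 µM of initiator, and they differ in how long they stand.

in all of them: free monomer 0.0050 M; initiator 100 µM

| flask | time |
|---|---|
| south-west | 80 s |
| north-west | 20 s |

    free monomer + initiator → living end + monomer in chains (k1 = 120 M⁻¹ s⁻¹)
    free monomer + living end → monomer in chains + living end, rate k2*[living end]*[free monomer] (k2 = 4500 M⁻¹ s⁻¹)
    monomer in chains + living end → free monomer + living end, rate k3*[living end] as long as [monomer in chains] is above zero (k3 = 5.3 s⁻¹)
    monomer in chains → over-reaction product (k4 = 9.6 × 10⁻⁵ s⁻¹)
    2 initiator → spent initiator (k5 = 1800 M⁻¹ s⁻¹)

- where a step has two of a species, its rate is k times that concentration squared, and two are used at each turn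
- the average divides the monomer in chains by the number of chains begun, living and dead together
- run time (south-west): 80 s

- which of the two ends with the longer chains by the average number of monomer units in a chain (chains begun, living or dead) ("neither" if they lie within 10%) (south-west / north-west / neither)
- average number of monomer units in a chain (chains begun, living or dead) at the end, south-west
- average number of monomer units in a chain (chains begun, living or dead) at the end, north-west

Reckon the length as a ratio of two amounts. Free monomer falls until adding a unit and dropping one run equally fast, at the equilibrium monomer level, 1.18 mM, so the chains can hold 3.82 mM. Each initiator either begins a chain or meets another initiator, and the two fates run equally fast at an initiator level of 167 µM, taking free monomer at its charge. Multiply that level by the natural log of one plus charge over level: 78.3 µM of chains begun. Allow the use of the charge, because initiator lasts 1.04 s at the start, less than the 2.84 s lifetime of free monomer's excess over its equilibrium level with that many living ends. The ratio is 48.8, the chain number: monomer the chains can hold, divided by chains begun.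

Now test it, since it holds no time. North-west's 20 s spans 7.04 lifetimes. Over-reaction has a half-life of 120 min, longer than 80 s, and by estimate takes 0.768% of the monomer in chains in south-west and 0.192% in north-west. The lengths should part by 0.576%, less than 10%. So commit to 48.4 south-west, 48.7 north-west, and neither.

The forecast said neither, with 49 south-west and 49.3 north-west, since the extra time “only lets the slow over-reaction remove under 1% of the monomer in chains”.

The flasks give neither: 49.4 south-west and 49.9 north-west. South-west holds over-reaction product equal to 0.555% of the free monomer charged at 80.0 s, and its length stands at 1.01 times the chain number. Now cut north-west's free monomer to 0.0020 M: the equal-fates level becomes 66.7 µM, and the chain number 13.5. That flask reads 14.0 at 20.0 s, with 59.3% of its charged free monomer still free.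

All constants were set for the occasion; no experiment stands behind them.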